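The disconnection is N1–C7a of ring A, the NH indole. In ring A the fusion carbon C3a has only two ortho neighbours, C4 and C7a, and C4 already carries N1' of ring B. A vinyl nitrene hung on the carbon that becomes C3 can therefore reach only C7a–H. One metal-free thermolysis thus closes the ring A pyrrole with fixed regiochemistry and leaves all aryl bromides untouched. The precursor is a (Z)-2-azidocinnamate whose benzene ring already bears the 5-bromoindol-1-yl group (future C4), bromine (future C5) and methoxy (future C7). Its aldehyde parent first activates the C4 fluoride for SNAr by the ring B nitrogen.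

Key step: step 4

Assumption: the target SMILES gives no configuration for the hindered C4–N1' axis and the molecule has no stereocentre, so the racemic axis is the goal and nothing stereochemical needs control.

Step 1
Reactants: 1 2-bromo-1-fluoro-4-methoxybenzene
Product: 4 3-bromo-2-fluoro-5-methoxybenzaldehyde, via (3-bromo-2-fluoro-5-methoxyphenyl)lithium 2 (not isolated), via lithium hemiaminal alkoxide 3 (not isolated)
Conditions: LiN(iPr)2 (LDA, commercial solution, 1.05 equiv), THF, −78 °C; DMF, −78 → −20 °C; 1 M HCl
Reagents that add atoms: N,N-dimethylformamide, CN(C)C=O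
Why: Directed ortho-lithiation with a lithium amide should take the C–H next to fluorine, the strongest acidifier on the ring and the less hindered of the two activated sites (as with 1-bromo-2-fluorobenzene), the aryllithium should not lose LiF at −78 °C, and DMF traps it in a Bouveault-type formylation that releases the aldehyde on acidic work-up.

Step 2
Reactants: 4 3-bromo-2-fluoro-5-methoxybenzaldehyde; 5 5-bromo-1H-indole
Product: 6 3-bromo-2-(5-bromo-1H-indol-1-yl)-5-methoxybenzaldehyde
Conditions: Cs2CO3 (2 equiv), DMF, 100 °C, N2
Reagents that add atoms: none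
Why: Nucleophilic aromatic substitution (SNAr) in which the cesium indolide attacks the fluorine-bearing carbon, activated by the ortho formyl group that stabilises the Meisenheimer intermediate, while the bromine, meta to the aldehyde, is not activated and stays.

Step 3
Reactants: 6 3-bromo-2-(5-bromo-1H-indol-1-yl)-5-methoxybenzaldehyde; 7 methyl 2-azidoacetate (4 equiv)
Product: 9 methyl (Z)-2-azido-3-[3-bromo-2-(5-bromo-1H-indol-1-yl)-5-methoxyphenyl]prop-2-enoate, via β-hydroxy azido ester aldol adduct 8 (not isolated)
Conditions: NaOMe (4 equiv), MeOH/THF, −15 → 0 °C; cold aq. NH4Cl; azides kept cold and shielded from light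
Reagents that add atoms: none
Why: Knoevenagel-type aldol condensation (first stage of the Hemetsberger–Knittel sequence) in which the azidoacetate enolate adds to the non-enolisable aldehyde and E1cB loss of hydroxide should give the conjugated azidocinnamate as the Z isomer, aryl trans to the ester, the usual outcome of this condensation.

Step 4
Reactants: 9 methyl (Z)-2-azido-3-[3-bromo-2-(5-bromo-1H-indol-1-yl)-5-methoxyphenyl]prop-2-enoate
Product: 11 methyl 5-bromo-4-(5-bromo-1H-indol-1-yl)-7-methoxy-1H-indole-2-carboxylate, via 2H-azirine-3-carboxylate 10 (not isolated)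
Conditions: slow addition to refluxing xylenes (final ≤0.05 M), 140 °C, N2
Reagents that add atoms: none
Why: This is a Hemetsberger–Knittel indole synthesis: at 140 °C the vinyl azide loses N2 to a 2H-azirine in equilibrium with the singlet vinyl nitrene. The nitrene nitrogen bonds to the ortho carbon C7a in a five-atom, six-electron (1,5) electrocyclisation, and a [1,5]-hydrogen shift from C7a to nitrogen restores aromaticity, so the pyrrole of ring A closes through the new N1–C7a bond, formally a nitrene insertion into an aromatic C–H bond. No stereocentre is created and the hindered C4–N1' axis is carried as the racemate. The step needs regioselectivity between the two carbons ortho to C3a, and the substrate secures it because C4 already bears N1', which leaves C7a–H as the only reachable position. It also needs the two C–Br bonds to survive and the intramolecular path to win over intermolecular ones, which the absence of any metal and the high dilution should provide.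

Step 5
Reactants: 11 methyl 5-bromo-4-(5-bromo-1H-indol-1-yl)-7-methoxy-1H-indole-2-carboxylate
Product: 13 5-bromo-4-(5-bromo-1H-indol-1-yl)-7-methoxy-1H-indole-2-carboxylic acid, via lithium carboxylate 12 (not isolated)
Conditions: LiOH·H2O (5 equiv), THF/MeOH/H2O, 50 °C; 1 M HCl to pH 2–3
Reagents that add atoms: lithium hydroxide, [Li+].[OH-]
Why: Saponification (acyl–oxygen ester hydrolysis) of an unhindered methyl ester, under which the aryl bromides, the aryl methyl ether and the N-aryl bond are inert, with acidification delivering the free acid.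

Step 6
Reactants: 13 5-bromo-4-(5-bromo-1H-indol-1-yl)-7-methoxy-1H-indole-2-carboxylic acid
Product: 14 5-bromo-4-(5-bromo-1H-indol-1-yl)-7-methoxy-1H-indole
Conditions: Ag2CO3 (15 mol%), AcOH (10 mol%), DMSO, 120 °C
Reagents that add atoms: none
Why: Silver-catalysed protodecarboxylation of a heteroaromatic acid, in which the silver carboxylate extrudes CO2 to a C2-silver indole that acetic acid protonates, and since monovalent silver does not insert into C–Br bonds both bromides should survive.

Step 7
Reactants: 14 5-bromo-4-(5-bromo-1H-indol-1-yl)-7-methoxy-1H-indole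
Product: 16 rivularin B (3,5-dibromo-4-(3,5-dibromo-1H-indol-1-yl)-7-methoxy-1H-indole), via ring A 3-monobromide 15 (not isolated)
Conditions: NBS (2.05 equiv), DMF, −20 → 0 °C, dark; aq. Na2S2O3/NaHCO3
Reagents that add atoms: N-bromosuccinimide, O=C1CCC(=O)N1Br
Why: Electrophilic aromatic bromination at the β-carbons C3 (ring A, expected to react first) and C3' (ring B), the most nucleophilic position of each indole, so two equivalents of NBS at low temperature should stop before C2, C2' or C6 react.

Compound list
1 | 2-bromo-1-fluoro-4-methoxybenzene | COc1ccc(F)c(Br)c1 | starting material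
2 | (3-bromo-2-fluoro-5-methoxyphenyl)lithium (not isolated) | [Li]c1cc(OC)cc(Br)c1F | intermediate
3 | lithium (3-bromo-2-fluoro-5-methoxyphenyl)(dimethylamino)methanolate (racemic, not isolated) | [Li+].[O-]C(N(C)C)c1cc(OC)cc(Br)c1F | intermediate
4 | 3-bromo-2-fluoro-5-methoxybenzaldehyde | O=Cc1cc(OC)cc(Br)c1F | intermediate
5 | 5-bromo-1H-indole | Brc1ccc2[nH]ccc2c1 | starting material
6 | 3-bromo-2-(5-bromo-1H-indol-1-yl)-5-methoxybenzaldehyde | O=Cc1cc(OC)cc(Br)c1-n1ccc2cc(Br)ccc21 | intermediate
7 | methyl 2-azidoacetate | COC(=O)CN=[N+]=[N-] | starting material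
8 | methyl 2-azido-3-[3-bromo-2-(5-bromo-1H-indol-1-yl)-5-methoxyphenyl]-3-hydroxypropanoate (diastereomer mixture, not isolated) | COC(=O)C(N=[N+]=[N-])C(O)c1cc(OC)cc(Br)c1-n1ccc2cc(Br)ccc21 | intermediate
9 | methyl (Z)-2-azido-3-[3-bromo-2-(5-bromo-1H-indol-1-yl)-5-methoxyphenyl]prop-2-enoate | COC(=O)/C(N=[N+]=[N-])=C/c1cc(OC)cc(Br)c1-n1ccc2cc(Br)ccc21 | intermediate
10 | methyl 2-[3-bromo-2-(5-bromo-1H-indol-1-yl)-5-methoxyphenyl]-2H-azirine-3-carboxylate (racemic, not isolated) | COC(=O)C1=NC1c1cc(OC)cc(Br)c1-n1ccc2cc(Br)ccc21 | intermediate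
11 | methyl 5-bromo-4-(5-bromo-1H-indol-1-yl)-7-methoxy-1H-indole-2-carboxylate | COC(=O)c1cc2c(-n3ccc4cc(Br)ccc43)c(Br)cc(OC)c2[nH]1 | intermediate
12 | lithium 5-bromo-4-(5-bromo-1H-indol-1-yl)-7-methoxy-1H-indole-2-carboxylate (not isolated) | [Li+].[O-]C(=O)c1cc2c(-n3ccc4cc(Br)ccc43)c(Br)cc(OC)c2[nH]1 | intermediate
13 | 5-bromo-4-(5-bromo-1H-indol-1-yl)-7-methoxy-1H-indole-2-carboxylic acid | OC(=O)c1cc2c(-n3ccc4cc(Br)ccc43)c(Br)cc(OC)c2[nH]1 | intermediate
14 | 5-bromo-4-(5-bromo-1H-indol-1-yl)-7-methoxy-1H-indole | COc1cc(Br)c(-n2ccc3cc(Br)ccc32)c2cc[nH]c12 | intermediate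
15 | 3,5-dibromo-4-(5-bromo-1H-indol-1-yl)-7-methoxy-1H-indole (not isolated) | COc1cc(Br)c(-n2ccc3cc(Br)ccc32)c2c(Br)c[nH]c12 | intermediate
16 | rivularin B, 3,5-dibromo-4-(3,5-dibromo-1H-indol-1-yl)-7-methoxy-1H-indole | COc1cc(Br)c(-n2cc(Br)c3cc(Br)ccc32)c2c(Br)c[nH]c12 | target

Total step count: 7. Longest linear sequence: 7 steps (1 to 16); 5 and 7 enter as purchased materials.

Steps most likely to fail

Step 4. After N2 loss at 140 °C the azirine–nitrene pair may be consumed by intermolecular coupling, or by attack on the electron-rich ring B beside it, faster than it cyclises onto C7a. The fallback sets out from 9 and separates nitrogen loss from C–N bond formation. Irradiation (365 nm LED, MeCN, 20 °C) should expel N2 at ambient temperature and allow 2H-azirine 10 to be isolated. The azirine is then ring-expanded in a separate catalysed reaction with FeCl2 (10 mol%) in THF at 60 °C: Lewis-acidic divalent iron opens the azirine C–N single bond and the iron-bound vinyl nitrenoid aminates C7a–H. The route is rejoined at 11. This fallback makes no compound outside the list (F0).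

Step 1. Deprotonation may partition between the C–H next to fluorine and the C–H flanked by bromine and methoxy, or the aryllithium may decay by halide loss or bromine migration before it is trapped. The fallback sets out from 1 and replaces the small, lithium-coordinating methoxy group by a bulky, non-coordinating silyl ether during the metalation.
- O-Demethylation (48% HBr, AcOH, reflux) should give 3-bromo-4-fluorophenol F1.
- TIPSCl and imidazole in DMF convert it into (3-bromo-4-fluorophenoxy)triisopropylsilane F2, in which both C–H bonds next to oxygen are shielded.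
- LiN(iPr)2 in THF at −78 °C can then only form [3-bromo-2-fluoro-5-(triisopropylsilyloxy)phenyl]lithium F3.
- DMF converts F3 into the lithium hemiaminal alkoxide F4, and acidic work-up gives 3-bromo-2-fluoro-5-(triisopropylsilyloxy)benzaldehyde F5.
- Desilylation (TBAF, AcOH, THF, 0 °C) gives 3-bromo-2-fluoro-5-hydroxybenzaldehyde F6.
- O-Methylation (MeI, K2CO3, DMF, 20 °C) rejoins the route at 4.

Step 3. The azidoacetate enolate may lose N2 and decompose faster than it adds to the hindered, electron-rich aldehyde, or the sequence may stall before dehydration. The fallback sets out from 6 and 7 and splits addition from elimination. Addition with NaOMe at −30 °C is stopped at the aldol stage and 8 is isolated. MsCl and Et3N in CH2Cl2 at 0 °C convert the alcohol into methyl 2-azido-3-[3-bromo-2-(5-bromo-1H-indol-1-yl)-5-methoxyphenyl]-3-(methanesulfonyloxy)propanoate F7. DBU then eliminates methanesulfonate and the route is rejoined at 9.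

Further compounds
F0 | step 4 | none | none
F1 | step 1 | 3-bromo-4-fluorophenol | Oc1ccc(F)c(Br)c1
F2 | step 1 | (3-bromo-4-fluorophenoxy)triisopropylsilane | CC(C)[Si](Oc1ccc(F)c(Br)c1)(C(C)C)C(C)C
F3 | step 1 | [3-bromo-2-fluoro-5-(triisopropylsilyloxy)phenyl]lithium | [Li]c1cc(O[Si](C(C)C)(C(C)C)C(C)C)cc(Br)c1F
F4 | step 1 | lithium [3-bromo-2-fluoro-5-(triisopropylsilyloxy)phenyl](dimethylamino)methanolate | [Li+].[O-]C(N(C)C)c1cc(O[Si](C(C)C)(C(C)C)C(C)C)cc(Br)c1F
F5 | step 1 | 3-bromo-2-fluoro-5-(triisopropylsilyloxy)benzaldehyde | O=Cc1cc(O[Si](C(C)C)(C(C)C)C(C)C)cc(Br)c1F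
F6 | step 1 | 3-bromo-2-fluoro-5-hydroxybenzaldehyde | O=Cc1cc(O)cc(Br)c1F
F7 | step 3 | methyl 2-azido-3-[3-bromo-2-(5-bromo-1H-indol-1-yl)-5-methoxyphenyl]-3-(methanesulfonyloxy)propanoate | COC(=O)C(N=[N+]=[N-])C(OS(C)(=O)=O)c1cc(OC)cc(Br)c1-n1ccc2cc(Br)ccc21
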